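The synthesis rests on cutting the bond between the side-chain methylene C3′ and the alkene carbon C2′ (chain C1′–C8′ counted outward from C6 of the dihydropyranone ring). The key step treats the hydroxyl-bearing C4′ as a latent ketone, so that C3′ is the α-carbon of a methyl ketone. A palladium-catalysed Migita–Kuwajima α-alkenylation joins the tin enolate of silyl enol ether 7 to the complete (E)-iodovinyl lactone 15, forming C3′–C2′ with retention of the E-alkene and with the unprotected lactone in place. An Evans–Tishchenko reduction then converts the C4′ ketone into the free 1,3-anti carbinol while delivering the acetate to O6′.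

Key step: step 10

Remark: cinnamaldehyde, 3,3-diethoxyprop-1-yne and all reagents are taken as purchasable; cyclopentadienyl rings on zirconium are drawn σ-bonded in the SMILES for simplicity.

Step 1
Reactants: 1 (E)-cinnamaldehyde
Product: 3 (S,E)-1-phenylhexa-1,5-dien-3-ol, via diisopinocampheylborinate 2 (not isolated)
Conditions: (−)-Ipc2BOMe, allylMgBr, Et2O, −78 °C to rt; then 1, −78 °C; then NaOH, H2O2, rt
Reagents that add atoms: allylmagnesium bromide, C=CC[Mg]Br
Why: Brown asymmetric allylboration through a chair-like six-membered transition state whose facial bias comes from the two isopinocampheyl groups derived from (+)-α-pinene, which should direct 1,2-addition to the Si face of the enal and set the (S)-carbinol C6′.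

Step 2
Reactants: 3 (S,E)-1-phenylhexa-1,5-dien-3-ol
Product: 4 tert-butyldimethylsilyl ether of (S,E)-1-phenylhexa-1,5-dien-3-ol
Conditions: TBSCl, imidazole, DMF, rt
Reagents that add atoms: tert-butyldimethylsilyl chloride, CC(C)(C)[Si](C)(C)Cl
Why: Imidazole-promoted silylation of the secondary allylic alcohol, which does not touch the stereocentre.

Step 3
Reactants: 4 tert-butyldimethylsilyl ether of (S,E)-1-phenylhexa-1,5-dien-3-ol
Product: 5 (S,E)-4-(tert-butyldimethylsilyloxy)-6-phenylhex-5-en-2-one
Conditions: PdCl2 (10 mol%), Cu(OAc)2 (20 mol%), O2 (1 atm), DMA/H2O 7:1, rt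
Reagents that add atoms: water, O
Why: Tsuji–Wacker oxidation, in which Markovnikov hydroxypalladation of the terminal alkene gives the methyl ketone while the 1,2-disubstituted styryl alkene and the silyl ether should stay untouched.

Step 4
Reactants: 5 (S,E)-4-(tert-butyldimethylsilyloxy)-6-phenylhex-5-en-2-one
Product: 7 (S,E)-4-(tert-butyldimethylsilyloxy)-6-phenyl-2-(trimethylsilyloxy)hexa-1,5-diene, via lithium enolate 6 (not isolated)
Conditions: LiN(iPr)2 (LDA, 1.1 equiv), THF, −78 °C; then TMSCl, −78 to 0 °C; non-aqueous work-up, used crude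
Reagents that add atoms: chlorotrimethylsilane, C[Si](C)(C)Cl
Why: Kinetic enolisation of the methyl ketone by the hindered amide base occurs at the methyl group, and O-silylation fixes the terminal enol silane so that C3′ becomes the nucleophilic carbon.

Step 5
Reactants: 8 3,3-diethoxyprop-1-yne
Product: 10 (E)-3,3-diethoxy-1-iodoprop-1-ene, via alkenylzirconocene chloride 9 (not isolated)
Conditions: Cp2Zr(H)Cl, THF, rt; then I2, 0 °C
Reagents that add atoms: iodine, II
Why: Hydrozirconation–iodination: syn addition places zirconium on the terminal carbon and iodinolysis of the C–Zr bond proceeds with retention, fixing the E-iodoalkene.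

Step 6
Reactants: 10 (E)-3,3-diethoxy-1-iodoprop-1-ene
Product: 11 (E)-3-iodoprop-2-enal
Conditions: 1 M aq. HCl, THF, 0 °C to rt; used at once as a solution
Reagents that add atoms: water, O
Why: Acid-catalysed acetal hydrolysis, with the E-enal being the thermodynamically favoured geometry.

Step 7
Reactants: 11 (E)-3-iodoprop-2-enal
Product: 13 (S,E)-1-iodohexa-1,5-dien-3-ol, via diisopinocampheylborinate 12 (not isolated)
Conditions: (−)-Ipc2BOMe, allylMgBr, Et2O, −78 °C to rt; then 11, −78 °C; then NaOH, H2O2, rt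
Reagents that add atoms: allylmagnesium bromide, C=CC[Mg]Br
Why: Brown asymmetric allylboration as in step 1, in which the same isopinocampheyl reagent should add to the Si face of the aldehyde and set the (S)-carbinol that becomes ring carbon C6.

Step 8
Reactants: 13 (S,E)-1-iodohexa-1,5-dien-3-ol
Product: 14 (S,E)-1-iodohexa-1,5-dien-3-yl prop-2-enoate
Conditions: acryloyl chloride, Et3N, CH2Cl2, −20 to 0 °C
Reagents that add atoms: acryloyl chloride, C=CC(=O)Cl
Why: Esterification of the secondary alcohol with the acid chloride, leaving the stereocentre untouched.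

Step 9
Reactants: 14 (S,E)-1-iodohexa-1,5-dien-3-yl prop-2-enoate
Product: 15 (S)-6-[(E)-2-iodoethenyl]-5,6-dihydro-2H-pyran-2-one
Conditions: second-generation Grubbs catalyst (5 mol%), CH2Cl2 (0.005 M), 40 °C
Reagents that add atoms: none
Why: Ring-closing metathesis between the terminal allyl alkene and the acrylate closes the six-membered unsaturated lactone with loss of ethylene, while the hindered, electron-poor iodoalkene should not engage the ruthenium carbene.

Step 10
Reactants: 7 (S,E)-4-(tert-butyldimethylsilyloxy)-6-phenyl-2-(trimethylsilyloxy)hexa-1,5-diene (1.2 equiv); 15 (S)-6-[(E)-2-iodoethenyl]-5,6-dihydro-2H-pyran-2-one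
Product: 17 (S)-6-[(1E,6S,7E)-6-(tert-butyldimethylsilyloxy)-4-oxo-8-phenylocta-1,7-dienyl]-5,6-dihydro-2H-pyran-2-one, via tributyltin enolate 16 (not isolated)
Conditions: Bu3SnF (1.2 equiv), PdCl2[P(o-tol)3]2 (5 mol%), degassed toluene, 70 °C
Reagents that add atoms: none
Why: Fluoride transfer from Bu3SnF to silicon converts 7 regiospecifically into the tin enolate 16; zerovalent palladium (formed in situ from the divalent precatalyst) inserts into the C–I bond of 15 with retention of the E geometry, the enolate passes from tin to palladium, and reductive elimination forms the C3′–C2′ bond. The closest known reaction type is the Migita–Kosugi/Kuwajima–Urabe palladium-catalysed α-alkenylation of tin enolates generated from methyl-ketone enol silanes. No ring is closed and no stereocentre is created; the E-alkene is carried over from 15, and the stereocentres C6 and C6′ lie outside the reacting atoms. The step needs regioselectivity for C3′ over C5′, which the kinetic enol silane of step 4 secures. It also needs chemoselectivity for the C–I bond over the unsaturated lactone and the allylic silyl ether, which the fast oxidative addition of alkenyl iodides and the neutral, base-free medium should secure.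

Step 11
Reactants: 17 (S)-6-[(1E,6S,7E)-6-(tert-butyldimethylsilyloxy)-4-oxo-8-phenylocta-1,7-dienyl]-5,6-dihydro-2H-pyran-2-one
Product: 18 (S)-6-[(1E,6S,7E)-6-hydroxy-4-oxo-8-phenylocta-1,7-dienyl]-5,6-dihydro-2H-pyran-2-one
Conditions: HF·pyridine, pyridine, THF, 0 °C to rt
Reagents that add atoms: none
Why: Fluoride-mediated silyl ether cleavage under buffered, non-basic conditions, chosen so that the β-hydroxy ketone should not undergo retro-aldol cleavage and the β,γ-alkene should not migrate.

Step 12
Reactants: 18 (S)-6-[(1E,6S,7E)-6-hydroxy-4-oxo-8-phenylocta-1,7-dienyl]-5,6-dihydro-2H-pyran-2-one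
Product: 20 (S)-6-[(1E,4R,6S,7E)-6-acetoxy-4-hydroxy-8-phenylocta-1,7-dienyl]-5,6-dihydro-2H-pyran-2-one, via acetaldehyde hemiacetal 19 (not isolated)
Conditions: SmI2 (30 mol%), CH3CHO (10 equiv), THF, −10 °C
Reagents that add atoms: acetaldehyde, CC=O
Why: Evans–Tishchenko reduction, in which the C6′ hydroxyl adds to acetaldehyde, trivalent samarium holds the hemiacetal and the C4′ ketone in a chair-like six-membered transition state, and intramolecular hydride transfer sets C4′ 1,3-anti to C6′ (4′R) while leaving the acetate on O6′ and the C4′ hydroxyl free.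

Compound list
1 | (E)-cinnamaldehyde | O=C/C=C/c1ccccc1 | starting material
2 | diisopinocampheylborinate of (S,E)-1-phenylhexa-1,5-dien-3-ol | B(O[C@H](/C=C/c1ccccc1)CC=C)([C@@H]1C[C@@H]2C[C@H]([C@H]1C)C2(C)C)[C@@H]1C[C@@H]2C[C@H]([C@H]1C)C2(C)C | intermediate
3 | (S,E)-1-phenylhexa-1,5-dien-3-ol | O[C@H](/C=C/c1ccccc1)CC=C | intermediate
4 | tert-butyldimethylsilyl ether of (S,E)-1-phenylhexa-1,5-dien-3-ol | CC(C)(C)[Si](C)(C)O[C@H](/C=C/c1ccccc1)CC=C | intermediate
5 | (S,E)-4-(tert-butyldimethylsilyloxy)-6-phenylhex-5-en-2-one | CC(C)(C)[Si](C)(C)O[C@H](/C=C/c1ccccc1)CC(C)=O | intermediate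
6 | lithium enolate of 5 (methyl side) | CC(C)(C)[Si](C)(C)O[C@H](/C=C/c1ccccc1)CC(=C)O[Li] | intermediate
7 | (S,E)-4-(tert-butyldimethylsilyloxy)-6-phenyl-2-(trimethylsilyloxy)hexa-1,5-diene | CC(C)(C)[Si](C)(C)O[C@H](/C=C/c1ccccc1)CC(=C)O[Si](C)(C)C | intermediate
8 | 3,3-diethoxyprop-1-yne | C#CC(OCC)OCC | starting material
9 | (E)-(3,3-diethoxyprop-1-enyl)zirconocene chloride | CCOC(OCC)/C=C/[Zr](Cl)(C1C=CC=C1)C1C=CC=C1 | intermediate
10 | (E)-3,3-diethoxy-1-iodoprop-1-ene | CCOC(OCC)/C=C/I | intermediate
11 | (E)-3-iodoprop-2-enal | O=C/C=C/I | intermediate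
12 | diisopinocampheylborinate of (S,E)-1-iodohexa-1,5-dien-3-ol | B(O[C@H](/C=C/I)CC=C)([C@@H]1C[C@@H]2C[C@H]([C@H]1C)C2(C)C)[C@@H]1C[C@@H]2C[C@H]([C@H]1C)C2(C)C | intermediate
13 | (S,E)-1-iodohexa-1,5-dien-3-ol | I/C=C/[C@@H](O)CC=C | intermediate
14 | (S,E)-1-iodohexa-1,5-dien-3-yl prop-2-enoate | C=CC(=O)O[C@H](/C=C/I)CC=C | intermediate
15 | (S)-6-[(E)-2-iodoethenyl]-5,6-dihydro-2H-pyran-2-one | I/C=C/[C@@H]1CC=CC(=O)O1 | intermediate
16 | tributyltin enolate of 5 (drawn as the C-bound α-stannyl ketone) | CC(C)(C)[Si](C)(C)O[C@H](/C=C/c1ccccc1)CC(=O)C[Sn](CCCC)(CCCC)CCCC | intermediate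
17 | (S)-6-[(1E,6S,7E)-6-(tert-butyldimethylsilyloxy)-4-oxo-8-phenylocta-1,7-dienyl]-5,6-dihydro-2H-pyran-2-one | CC(C)(C)[Si](C)(C)O[C@H](/C=C/c1ccccc1)CC(=O)C/C=C/[C@@H]1CC=CC(=O)O1 | intermediate
18 | (S)-6-[(1E,6S,7E)-6-hydroxy-4-oxo-8-phenylocta-1,7-dienyl]-5,6-dihydro-2H-pyran-2-one | O[C@H](/C=C/c1ccccc1)CC(=O)C/C=C/[C@@H]1CC=CC(=O)O1 | intermediate
19 | acetaldehyde hemiacetal of 18 at O6′ (samarium-bound in the flask) | CC(O)O[C@H](/C=C/c1ccccc1)CC(=O)C/C=C/[C@@H]1CC=CC(=O)O1 | intermediate
20 | (S)-6-[(1E,4R,6S,7E)-6-acetoxy-4-hydroxy-8-phenylocta-1,7-dienyl]-5,6-dihydro-2H-pyran-2-one | CC(=O)O[C@H](/C=C/c1ccccc1)C[C@H](O)C/C=C/[C@@H]1CC=CC(=O)O1 | target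

Total step count: 12
Longest linear sequence: 8 steps (steps 5 to 9, then 10 to 12)

Steps most likely to fail

Step 10 (key coupling). The new β,γ-alkene may migrate into conjugation with the C4′ ketone in the tin enolate/fluoride medium, the tin enolate may add in conjugate fashion to the unsaturated lactone, or zerovalent palladium may ionise the allylic C6–O bond at 70 °C and erode the C6 configuration. The fallback is a B-alkyl Suzuki–Miyaura coupling followed by oxidation; it sets out from 7 and 15 and comes back at 17. Hydroboration of enol silane 7 with 9-BBN (THF, 0 °C to rt, boron on the terminal carbon C3′) would give the β-silyloxyalkyl borane F1. This is coupled at room temperature with 15 (PdCl2(dppf), AsPh3, Cs2CO3, DMF/THF/H2O). The labile trimethylsilyl ether is lost on citric acid work-up, leaving the C4′-epimeric homoallylic alcohols F2. Dess–Martin periodinane (NaHCO3, CH2Cl2) then oxidises both epimers to ketone 17.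

Step 12. Retro-aldol cleavage or migration of the β,γ-alkene may occur under the samarium alkoxide, or hydride transfer may stall at the hemiacetal. The fallback acylates first and sets C4′ by reagent control; it runs from 18 to 20. Acetylation of 18 (Ac2O, pyridine, 0 °C) would give the β-acetoxy ketone F3. A ketoreductase (NADPH-dependent alcohol dehydrogenase, glucose/glucose dehydrogenase recycling, phosphate buffer pH 7 with DMSO, 30 °C), selected by screening for the (R)-alcohol, then reduces the C4′ ketone to give 20.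

Step 11. During the slow cleavage of the robust silyl ether, acid may ionise and dehydrate the styryl carbinol β to the ketone, or the alkene may migrate. The fallback uses a protecting group that leaves at work-up; it sets out from 3 and comes back at 18. Tsuji–Wacker oxidation of the free alcohol 3 (PdCl2, Cu(OAc)2, O2, DMA/H2O) would give (S,E)-4-hydroxy-6-phenylhex-5-en-2-one F4. Double deprotonation (LiN(iPr)2, 2.2 equiv, THF, −78 °C) and TMSCl give the bis-silylated enol silane F5. Coupling with 15 under the conditions of step 10 gives the trimethylsilyl ether F6, which is cleaved in a citric acid/MeOH work-up to give 18.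

Further compounds
F1 | step 10 | B-[(2RS,4S,5E)-4-(tert-butyldimethylsilyloxy)-6-phenyl-2-(trimethylsilyloxy)hex-5-enyl]-9-borabicyclo[3.3.1]nonane | CC(C)(C)[Si](C)(C)O[C@H](/C=C/c1ccccc1)CC(O[Si](C)(C)C)CB1C2CCCC1CCC2
F2 | step 10 | (S)-6-[(1E,4RS,6S,7E)-6-(tert-butyldimethylsilyloxy)-4-hydroxy-8-phenylocta-1,7-dienyl]-5,6-dihydro-2H-pyran-2-one | CC(C)(C)[Si](C)(C)O[C@H](/C=C/c1ccccc1)CC(O)C/C=C/[C@@H]1CC=CC(=O)O1
F3 | step 12 | (S)-6-[(1E,6S,7E)-6-acetoxy-4-oxo-8-phenylocta-1,7-dienyl]-5,6-dihydro-2H-pyran-2-one | CC(=O)O[C@H](/C=C/c1ccccc1)CC(=O)C/C=C/[C@@H]1CC=CC(=O)O1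
F4 | step 11 | (S,E)-4-hydroxy-6-phenylhex-5-en-2-one | O[C@H](/C=C/c1ccccc1)CC(C)=O
F5 | step 11 | (S,E)-6-phenyl-2,4-bis(trimethylsilyloxy)hexa-1,5-diene | C[Si](C)(C)O[C@H](/C=C/c1ccccc1)CC(=C)O[Si](C)(C)C
F6 | step 11 | (S)-6-[(1E,6S,7E)-4-oxo-8-phenyl-6-(trimethylsilyloxy)octa-1,7-dienyl]-5,6-dihydro-2H-pyran-2-one | C[Si](C)(C)O[C@H](/C=C/c1ccccc1)CC(=O)C/C=C/[C@@H]1CC=CC(=O)O1
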